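The α-methylene-γ-lactone ring is cut at its Cα–Cβ bond, C11–C7 (ring carbons C1–C10: C1 carbinol, C4=C5, C6 lactone oxygen, C9 ketone, C10 methyl; lactone C11, C12 carbonyl, C13 methylene). The key step exploits that C7, the lactone β-carbon and ring-fusion atom, sits between two oxygen-bearing carbons (C6, C8): C6–C8 are C2–C4 of L-arabinose. A phosphonoacetate carbanion tethered to O6 displaces the C7 oxygen of an open-chain 7,8-cyclic sulfate with inversion, closing the lactone, unmasking O8 and, after olefination with formaldehyde in the same flask, installing C13. An acyloxy-directed anti-aldol (C10, C1) and ring-closing metathesis (C4=C5) complete the ten-membered ring.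

Key step: step 7

Remark: 2 is used as its anomer mixture (the anomeric centre is destroyed in step 2), 21 as its C9 epimer mixture (C9 becomes the ketone), and 10 is drawn in its C–H form although the excess NaH keeps it as the carbanion.

Step 1
Reactants: 1 L-arabinose
Product: 2 3,4-O-isopropylidene-L-arabinopyranose
Conditions: Me2C(OMe)2, TsOH·H2O (cat.), DMF, rt
Reagents that add atoms: 2,2-dimethoxypropane COC(C)(C)OC
Why: Acid-catalysed acetal exchange (acetonide protection) should select the cis-3,4-diol of the pyranose and leave O1 and O2 free; no stereocentre is formed.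

Step 2
Reactants: 2 3,4-O-isopropylidene-L-arabinopyranose
Product: 3 (1S)-1-[(4R,5S)-5-(hydroxymethyl)-2,2-dimethyl-1,3-dioxolan-4-yl]prop-2-en-1-ol
Conditions: Ph3PCH3Br, KOtBu, THF, 0 °C to 50 °C
Reagents that add atoms: methyltriphenylphosphonium bromide C[P+](c1ccccc1)(c1ccccc1)c1ccccc1.[Br-]
Why: Wittig methylenation of the open-chain aldehyde form of the lactol should turn sugar C1 into the C5 vinyl group and free O6 and O9; the three carbinol centres are carried over unchanged, the neighbouring alkoxide guarding C6 against enolisation.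

Step 3
Reactants: 3 (1S)-1-[(4R,5S)-5-(hydroxymethyl)-2,2-dimethyl-1,3-dioxolan-4-yl]prop-2-en-1-ol
Product: 4 (1S)-1-[(4R,5S)-5-[(tert-butyldiphenylsilyl)oxymethyl]-2,2-dimethyl-1,3-dioxolan-4-yl]prop-2-en-1-ol
Conditions: TBDPSCl, imidazole, CH2Cl2, 0 °C
Reagents that add atoms: tert-butyl(chloro)diphenylsilane CC(C)(C)[Si](Cl)(c1ccccc1)c1ccccc1
Why: Silyl ether formation with the bulky chloride should be selective for the primary C9 hydroxyl over the secondary allylic C6 hydroxyl.

Step 4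
Reactants: 4 (1S)-1-[(4R,5S)-5-[(tert-butyldiphenylsilyl)oxymethyl]-2,2-dimethyl-1,3-dioxolan-4-yl]prop-2-en-1-ol; 5 2-(diethoxyphosphoryl)acetic acid
Product: 6 (1S)-1-[(4R,5S)-5-[(tert-butyldiphenylsilyl)oxymethyl]-2,2-dimethyl-1,3-dioxolan-4-yl]prop-2-en-1-yl 2-(diethoxyphosphoryl)acetate
Conditions: DCC, DMAP (cat.), CH2Cl2, 0 °C to rt
Reagents that add atoms: none
Why: Steglich esterification should place the phosphonoacetate tether (the later C11–C12 unit) on O6 with retention at C6.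

Step 5
Reactants: 6 (1S)-1-[(4R,5S)-5-[(tert-butyldiphenylsilyl)oxymethyl]-2,2-dimethyl-1,3-dioxolan-4-yl]prop-2-en-1-yl 2-(diethoxyphosphoryl)acetate
Product: 7 (2S,3S,4S)-1-[(tert-butyldiphenylsilyl)oxy]-2,3-dihydroxyhex-5-en-4-yl 2-(diethoxyphosphoryl)acetate
Conditions: AcOH/H2O (4:1), 40 °C
Reagents that add atoms: none
Why: Acid hydrolysis of the dioxolane (acetal cleavage) should free the 7,8-diol while the silyl ether, allylic ester and phosphonate persist; the mild acid limits acyl migration from O6 to O7.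

Step 6
Reactants: 7 (2S,3S,4S)-1-[(tert-butyldiphenylsilyl)oxy]-2,3-dihydroxyhex-5-en-4-yl 2-(diethoxyphosphoryl)acetate
Product: 9 (1S)-1-[(4R,5S)-5-[(tert-butyldiphenylsilyl)oxymethyl]-2,2-dioxo-1,3,2-dioxathiolan-4-yl]prop-2-en-1-yl 2-(diethoxyphosphoryl)acetate, via cyclic sulfite 8 (not isolated)
Conditions: SOCl2, Et3N, CH2Cl2, 0 °C; then RuCl3·xH2O (cat.), NaIO4, MeCN/H2O, 0 °C
Reagents that add atoms: thionyl chloride O=S(Cl)Cl; sodium periodate [Na+].[O-]I(=O)(=O)=O
Why: Two-stage cyclic sulfate synthesis (sulfite formation, then RuO4-catalysed oxidation at sulfur) should activate the C7 and C8 oxygens without touching either C–O configuration; oxidation at sulfur is expected to be much faster than attack on the deactivated allylic vinyl group.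

Step 7
Reactants: 9 (1S)-1-[(4R,5S)-5-[(tert-butyldiphenylsilyl)oxymethyl]-2,2-dioxo-1,3,2-dioxathiolan-4-yl]prop-2-en-1-yl 2-(diethoxyphosphoryl)acetate
Product: 12 (4R,5S)-4-[(1R)-2-[(tert-butyldiphenylsilyl)oxy]-1-hydroxyethyl]-5-ethenyl-3-methylideneoxolan-2-one, via phosphonolactone sodium sulfate 10 (not isolated), via methylenelactone sodium sulfate 11 (not isolated)
Conditions: NaH (2.2 equiv), THF, 0 °C to rt; then (CH2O)n, rt; then H2SO4 (cat.), H2O, THF, rt
Reagents that add atoms: formaldehyde (as paraformaldehyde) C=O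
Why: Deprotonation gives the phosphonate-stabilised carbanion at C11, which should attack C7 of the cyclic sulfate anti to the C7–O bond (intramolecular SN2 C-alkylation), so that the arabinose C3 oxygen is replaced by carbon with inversion while C6 and C8 stay untouched. The closest known reactions are the C-alkylation of malonate and phosphonoacetate anions by 1,2-cyclic sulfates and the telescoped intramolecular Michael/olefination of O-tethered phosphonoacetates; here the same tether closes the five-membered lactone in the 5-exo-tet mode, the carbanion being stabilised exocyclically by phosphorus so that the usual enolate constraint on five-ring closure does not apply. The new stereocentre C7 is controlled only by the configuration of the C7–O bond (chirality transfer by inversion), which also fixes the cis relation of the C6 vinyl group and the C8 side chain on the lactone. The step needs C7-over-C8 regioselectivity and C- over O-alkylation: the tether reaches C7 through a five-membered transition state but C8 only through a 6-endo path with a poor backside trajectory, and the sodium counter-ion in THF with the soft phosphorus-stabilised carbanion should favour attack through carbon. The second equivalent of NaH keeps the phosphono lactone as its anion, which olefinates formaldehyde (Horner–Wadsworth–Emmons) to install C13, and acid then hydrolyses the sulfate monoester with S–O cleavage, unmasking O8 with retention.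

Step 8
Reactants: 13 methyl (Z)-2-methylbut-2-enoate (methyl angelate)
Product: 14 (Z)-2-methylbut-2-en-1-ol
Conditions: iBu2AlH (2.2 equiv), CH2Cl2, −78 °C to 0 °C; aq. KNaC4H4O6
Reagents that add atoms: none
Why: Ester reduction with the aluminium hydride at low temperature should give the allylic alcohol without Z-to-E isomerisation of the angelate double bond.

Step 9
Reactants: 14 (Z)-2-methylbut-2-en-1-ol
Product: 15 [(2S,3R)-2,3-dimethyloxiran-2-yl]methanol
Conditions: Ti(OiPr)4 (cat.), L-(+)-diisopropyl tartrate (cat.), tBuOOH, 4 Å molecular sieves, CH2Cl2, −20 °C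
Reagents that add atoms: tert-butyl hydroperoxide CC(C)(C)OO
Why: Sharpless asymmetric epoxidation with the L-(+)-tartrate should deliver oxygen to the face that gives the (2S,3R)-epoxy alcohol, the Z geometry fixing the cis relation of the carbinol carbon and the C3 methyl.

Step 10
Reactants: 15 [(2S,3R)-2,3-dimethyloxiran-2-yl]methanol
Product: 16 (2R,3R)-2,3-dimethyloxirane-2-carboxylic acid
Conditions: RuCl3·xH2O (cat.), NaIO4, CCl4/MeCN/H2O, rt
Reagents that add atoms: sodium periodate [Na+].[O-]I(=O)(=O)=O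
Why: RuO4-catalysed oxidation of the primary alcohol to the acid should leave the oxirane and both stereocentres intact (the descriptor at C2 changes only through the priority switch).

Step 11
Reactants: 12 (4R,5S)-4-[(1R)-2-[(tert-butyldiphenylsilyl)oxy]-1-hydroxyethyl]-5-ethenyl-3-methylideneoxolan-2-one; 16 (2R,3R)-2,3-dimethyloxirane-2-carboxylic acid
Product: 18 (1R)-2-[(tert-butyldiphenylsilyl)oxy]-1-[(2S,3S)-2-ethenyl-4-methylidene-5-oxooxolan-3-yl]ethyl (2R,3R)-2,3-dimethyloxirane-2-carboxylate, via mixed anhydride 17 (not isolated)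
Conditions: 16, 2,4,6-trichlorobenzoyl chloride, Et3N, toluene, rt; then 12, DMAP, toluene, rt
Reagents that add atoms: none
Why: Yamaguchi esterification should acylate the hindered C8 hydroxyl with the α-quaternary acid through the mixed anhydride; 12 is used at once so that the free O8 cannot translactonise, and both partners keep their configuration.

Step 12
Reactants: 18 (1R)-2-[(tert-butyldiphenylsilyl)oxy]-1-[(2S,3S)-2-ethenyl-4-methylidene-5-oxooxolan-3-yl]ethyl (2R,3R)-2,3-dimethyloxirane-2-carboxylate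
Product: 19 (1R)-1-[(2S,3S)-2-ethenyl-4-methylidene-5-oxooxolan-3-yl]-2-hydroxyethyl (2R,3R)-2,3-dimethyloxirane-2-carboxylate
Conditions: HF·pyridine, pyridine, THF, 0 °C to rt
Reagents that add atoms: none
Why: Buffered fluoride desilylation should cleave the primary silyl ether while sparing the oxirane, the esters and the methylene lactone, and the slightly acidic medium disfavours acyl migration from O8 to O9.

Step 13
Reactants: 19 (1R)-1-[(2S,3S)-2-ethenyl-4-methylidene-5-oxooxolan-3-yl]-2-hydroxyethyl (2R,3R)-2,3-dimethyloxirane-2-carboxylate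
Product: 20 (1R)-1-[(2S,3S)-2-ethenyl-4-methylidene-5-oxooxolan-3-yl]-2-oxoethyl (2R,3R)-2,3-dimethyloxirane-2-carboxylate
Conditions: Dess–Martin periodinane, CH2Cl2, 0 °C to rt
Reagents that add atoms: none
Why: Dess–Martin oxidation should give the α-acyloxy aldehyde under non-basic conditions so that C8 is not epimerised; the aldehyde is used crude.

Step 14
Reactants: 20 (1R)-1-[(2S,3S)-2-ethenyl-4-methylidene-5-oxooxolan-3-yl]-2-oxoethyl (2R,3R)-2,3-dimethyloxirane-2-carboxylate
Product: 21 (1R)-1-[(2S,3S)-2-ethenyl-4-methylidene-5-oxooxolan-3-yl]-2-hydroxybutyl (2R,3R)-2,3-dimethyloxirane-2-carboxylate (C9 epimers)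
Conditions: EtMgBr, THF, −78 °C; aq. NH4Cl at −78 °C
Reagents that add atoms: ethylmagnesium bromide CC[Mg]Br
Why: Grignard addition to the aldehyde at −78 °C should outrun attack on the lactone and the hindered ester; the new C9 carbinol forms as an epimer mixture that does not matter because C9 becomes the ketone, and the cold quench limits acyl shift to the alkoxide.

Step 15
Reactants: 21 (1R)-1-[(2S,3S)-2-ethenyl-4-methylidene-5-oxooxolan-3-yl]-2-hydroxybutyl (2R,3R)-2,3-dimethyloxirane-2-carboxylate (C9 epimers)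
Product: 22 (1R)-1-[(2S,3S)-2-ethenyl-4-methylidene-5-oxooxolan-3-yl]-2-oxobutyl (2R,3R)-2,3-dimethyloxirane-2-carboxylate
Conditions: Dess–Martin periodinane, CH2Cl2, rt
Reagents that add atoms: none
Why: Dess–Martin oxidation should converge both C9 epimers to the ethyl ketone without enolisation toward C8.

Step 16
Reactants: 23 ethyl 4-methylpent-4-enoate
Product: 24 4-methylpent-4-enal
Conditions: iBu2AlH (1.05 equiv), CH2Cl2, −78 °C; aq. KNaC4H4O6
Reagents that add atoms: none
Why: Partial ester reduction at −78 °C should stop at the tetrahedral aluminate, which gives the aldehyde on work-up.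

Step 17
Reactants: 22 (1R)-1-[(2S,3S)-2-ethenyl-4-methylidene-5-oxooxolan-3-yl]-2-oxobutyl (2R,3R)-2,3-dimethyloxirane-2-carboxylate; 24 4-methylpent-4-enal
Product: 27 (1R,3S,4S)-1-[(2S,3S)-2-ethenyl-4-methylidene-5-oxooxolan-3-yl]-4-hydroxy-3,7-dimethyl-2-oxooct-7-en-1-yl (2R,3R)-2,3-dimethyloxirane-2-carboxylate, via boron enolate 25 (not isolated), via boron aldolate 26 (not isolated)
Conditions: Cy2BCl, Me2NEt, Et2O, 0 °C; then 24, −78 °C to −20 °C; then H2O2, MeOH, pH 7 buffer, 0 °C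
Reagents that add atoms: none
Why: Paterson anti-aldol: the chloroborane and amine should give the E enol borinate on the ethyl side, and the chair transition state with the C8 acyloxy carbonyl turned toward the aldehyde (formyl hydrogen bond) and C8–H eclipsing the enolate sets the C10 methyl syn to O8 and the C1 hydroxyl anti to that methyl, i.e. 10S and 1S.

Step 18
Reactants: 27 (1R,3S,4S)-1-[(2S,3S)-2-ethenyl-4-methylidene-5-oxooxolan-3-yl]-4-hydroxy-3,7-dimethyl-2-oxooct-7-en-1-yl (2R,3R)-2,3-dimethyloxirane-2-carboxylate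
Product: 28 (3aS,4R,6S,7S,10Z,11aS)-7-hydroxy-6,10-dimethyl-3-methylidene-2,5-dioxo-2,3,3a,4,5,6,7,8,9,11a-decahydrocyclodeca[b]furan-4-yl (2R,3R)-2,3-dimethyloxirane-2-carboxylate (CNP0149149.1)
Conditions: second-generation Grubbs catalyst RuCl2(=CHPh)(PCy3)(H2IMes) (10 mol%), CH2Cl2 (1 mM), 40 °C
Reagents that add atoms: none
Why: Ring-closing metathesis between the C5 vinyl and C4 isopropenyl groups should form the ten-membered ring with loss of ethylene; in a ring of this size only the cis ring olefin (4Z) is expected, the cis-fused lactone and the sp2 C9 pre-organise the chain, and the conjugated exocyclic methylene is a poor metathesis partner.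

Compound list
1 | L-arabinose (pyranose form) | OC1OC[C@H](O)[C@H](O)[C@H]1O | starting material
2 | 3,4-O-isopropylidene-L-arabinopyranose (anomer mixture) | OC1OC[C@@H]2OC(C)(C)O[C@@H]2[C@H]1O | intermediate
3 | (1S)-1-[(4R,5S)-5-(hydroxymethyl)-2,2-dimethyl-1,3-dioxolan-4-yl]prop-2-en-1-ol | C=C[C@H](O)[C@H]1OC(C)(C)O[C@H]1CO | intermediate
4 | (1S)-1-[(4R,5S)-5-[(tert-butyldiphenylsilyl)oxymethyl]-2,2-dimethyl-1,3-dioxolan-4-yl]prop-2-en-1-ol | C=C[C@H](O)[C@H]1OC(C)(C)O[C@H]1CO[Si](c1ccccc1)(c1ccccc1)C(C)(C)C | intermediate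
5 | 2-(diethoxyphosphoryl)acetic acid | CCOP(=O)(CC(=O)O)OCC | starting material
6 | (1S)-1-[(4R,5S)-5-[(tert-butyldiphenylsilyl)oxymethyl]-2,2-dimethyl-1,3-dioxolan-4-yl]prop-2-en-1-yl 2-(diethoxyphosphoryl)acetate | C=C[C@H](OC(=O)CP(=O)(OCC)OCC)[C@H]1OC(C)(C)O[C@H]1CO[Si](c1ccccc1)(c1ccccc1)C(C)(C)C | intermediate
7 | (2S,3S,4S)-1-[(tert-butyldiphenylsilyl)oxy]-2,3-dihydroxyhex-5-en-4-yl 2-(diethoxyphosphoryl)acetate | C=C[C@H](OC(=O)CP(=O)(OCC)OCC)[C@@H](O)[C@@H](O)CO[Si](c1ccccc1)(c1ccccc1)C(C)(C)C | intermediate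
8 | (1S)-1-[(4R,5S)-5-[(tert-butyldiphenylsilyl)oxymethyl]-2-oxo-1,3,2-dioxathiolan-4-yl]prop-2-en-1-yl 2-(diethoxyphosphoryl)acetate (cyclic sulfite; sulfur epimers) | C=C[C@H](OC(=O)CP(=O)(OCC)OCC)[C@H]1OS(=O)O[C@H]1CO[Si](c1ccccc1)(c1ccccc1)C(C)(C)C | intermediate
9 | (1S)-1-[(4R,5S)-5-[(tert-butyldiphenylsilyl)oxymethyl]-2,2-dioxo-1,3,2-dioxathiolan-4-yl]prop-2-en-1-yl 2-(diethoxyphosphoryl)acetate (cyclic sulfate) | C=C[C@H](OC(=O)CP(=O)(OCC)OCC)[C@H]1OS(=O)(=O)O[C@H]1CO[Si](c1ccccc1)(c1ccccc1)C(C)(C)C | intermediate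
10 | sodium (1R)-2-[(tert-butyldiphenylsilyl)oxy]-1-[(2S,3S)-4-(diethoxyphosphoryl)-2-ethenyl-5-oxooxolan-3-yl]ethyl sulfate (C11 epimers) | CCOP(=O)(OCC)C1C(=O)O[C@@H](C=C)[C@H]1[C@@H](OS(=O)(=O)[O-])CO[Si](c1ccccc1)(c1ccccc1)C(C)(C)C.[Na+] | intermediate
11 | sodium (1R)-2-[(tert-butyldiphenylsilyl)oxy]-1-[(2S,3S)-2-ethenyl-4-methylidene-5-oxooxolan-3-yl]ethyl sulfate | C=C1C(=O)O[C@@H](C=C)[C@H]1[C@@H](OS(=O)(=O)[O-])CO[Si](c1ccccc1)(c1ccccc1)C(C)(C)C.[Na+] | intermediate
12 | (4R,5S)-4-[(1R)-2-[(tert-butyldiphenylsilyl)oxy]-1-hydroxyethyl]-5-ethenyl-3-methylideneoxolan-2-one | C=C1C(=O)O[C@@H](C=C)[C@H]1[C@@H](O)CO[Si](c1ccccc1)(c1ccccc1)C(C)(C)C | intermediate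
13 | methyl (Z)-2-methylbut-2-enoate (methyl angelate) | C/C=C(/C)C(=O)OC | starting material
14 | (Z)-2-methylbut-2-en-1-ol | C/C=C(/C)CO | intermediate
15 | [(2S,3R)-2,3-dimethyloxiran-2-yl]methanol | OC[C@]1(C)O[C@@H]1C | intermediate
16 | (2R,3R)-2,3-dimethyloxirane-2-carboxylic acid | OC(=O)[C@]1(C)O[C@@H]1C | intermediate
17 | (2R,3R)-2,3-dimethyloxirane-2-carboxylic 2,4,6-trichlorobenzoic anhydride | O=C(OC(=O)[C@]1(C)O[C@@H]1C)c1c(Cl)cc(Cl)cc1Cl | intermediate
18 | (1R)-2-[(tert-butyldiphenylsilyl)oxy]-1-[(2S,3S)-2-ethenyl-4-methylidene-5-oxooxolan-3-yl]ethyl (2R,3R)-2,3-dimethyloxirane-2-carboxylate | C=C1C(=O)O[C@@H](C=C)[C@H]1[C@@H](OC(=O)[C@]2(C)O[C@@H]2C)CO[Si](c1ccccc1)(c1ccccc1)C(C)(C)C | intermediate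
19 | (1R)-1-[(2S,3S)-2-ethenyl-4-methylidene-5-oxooxolan-3-yl]-2-hydroxyethyl (2R,3R)-2,3-dimethyloxirane-2-carboxylate | C=C1C(=O)O[C@@H](C=C)[C@H]1[C@@H](OC(=O)[C@]2(C)O[C@@H]2C)CO | intermediate
20 | (1R)-1-[(2S,3S)-2-ethenyl-4-methylidene-5-oxooxolan-3-yl]-2-oxoethyl (2R,3R)-2,3-dimethyloxirane-2-carboxylate | C=C1C(=O)O[C@@H](C=C)[C@H]1[C@@H](OC(=O)[C@]2(C)O[C@@H]2C)C=O | intermediate
21 | (1R)-1-[(2S,3S)-2-ethenyl-4-methylidene-5-oxooxolan-3-yl]-2-hydroxybutyl (2R,3R)-2,3-dimethyloxirane-2-carboxylate (C9 epimers) | C=C1C(=O)O[C@@H](C=C)[C@H]1[C@@H](OC(=O)[C@]2(C)O[C@@H]2C)C(O)CC | intermediate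
22 | (1R)-1-[(2S,3S)-2-ethenyl-4-methylidene-5-oxooxolan-3-yl]-2-oxobutyl (2R,3R)-2,3-dimethyloxirane-2-carboxylate | C=C1C(=O)O[C@@H](C=C)[C@H]1[C@@H](OC(=O)[C@]2(C)O[C@@H]2C)C(=O)CC | intermediate
23 | ethyl 4-methylpent-4-enoate | C=C(C)CCC(=O)OCC | starting material
24 | 4-methylpent-4-enal | C=C(C)CCC=O | intermediate
25 | (E)-dicyclohexylboron enolate of 22 | C=C1C(=O)O[C@@H](C=C)[C@H]1[C@@H](OC(=O)[C@]2(C)O[C@@H]2C)/C(OB(C2CCCCC2)C2CCCCC2)=C\C | intermediate
26 | dicyclohexylboron aldolate of 27 (boron on O1) | C=C1C(=O)O[C@@H](C=C)[C@H]1[C@@H](OC(=O)[C@]2(C)O[C@@H]2C)C(=O)[C@@H](C)[C@@H](OB(C2CCCCC2)C2CCCCC2)CCC(C)=C | intermediate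
27 | (1R,3S,4S)-1-[(2S,3S)-2-ethenyl-4-methylidene-5-oxooxolan-3-yl]-4-hydroxy-3,7-dimethyl-2-oxooct-7-en-1-yl (2R,3R)-2,3-dimethyloxirane-2-carboxylate | C=C1C(=O)O[C@@H](C=C)[C@H]1[C@@H](OC(=O)[C@]2(C)O[C@@H]2C)C(=O)[C@@H](C)[C@@H](O)CCC(C)=C | intermediate
28 | (3aS,4R,6S,7S,10Z,11aS)-7-hydroxy-6,10-dimethyl-3-methylidene-2,5-dioxo-2,3,3a,4,5,6,7,8,9,11a-decahydrocyclodeca[b]furan-4-yl (2R,3R)-2,3-dimethyloxirane-2-carboxylate (CNP0149149.1) | C=C1C(=O)O[C@H]2/C=C(/C)CC[C@H](O)[C@H](C)C(=O)[C@H](OC(=O)[C@]3(C)O[C@@H]3C)[C@@H]12 | target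

Total step count: 18. Longest linear sequence: 14 steps (steps 1–7, 11–15, 17 and 18, from 1 to 28).

Steps most likely to fail

1. Step 18 (ring-closing metathesis). Loading of ruthenium onto the hindered 1,1-disubstituted olefin may be slow and the forming trisubstituted cyclodecene is strained, so intermolecular metathesis at the C5 vinyl group (dimers, oligomers) could outrun ring closure. Fallback, a relay ring-closing metathesis that sets out from 22 and comes back at 28: geraniol is O-allylated (NaH, allyl bromide, THF) to allyl geranyl ether F1, the electron-rich 6,7-olefin is epoxidised (mCPBA, CH2Cl2, −20 °C) to epoxide F2, and HIO4 in THF/H2O cleaves it to the relay aldehyde F3. The aldol of step 17 between 22 (through 25) and F3 should give, through boron aldolate F4, the relay adduct F5. With the same ruthenium catalyst the carbene loads at the unhindered allyl ether terminus, expels 2,5-dihydrofuran and is thereby placed on C4, from where it closes onto the C5 vinyl group to give 28.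

2. Step 7 (key cyclisation). The carbanion may alkylate through the ester carbonyl oxygen (cyclic ketene acetal), or displacement at the oxygen-flanked secondary C7 may be so slow that elimination or intermolecular alkylation competes. Fallback with a malonate, whose C-alkylation by cyclic sulfates is established, setting out from 4 and coming back at 12: 4 is esterified with mono-tert-butyl malonate (DCC, DMAP) to malonate ester F6, hydrolysed (AcOH/H2O, 40 °C) to diol F7, and taken through cyclic sulfite F8 to cyclic sulfate F9 under the conditions of step 6. NaH in THF should then close the lactone by the same 5-exo-tet C-alkylation to sodium sulfate F10, and H2SO4 (cat.)/H2O/THF gives hydroxy lactone ester F11. CF3CO2H in CH2Cl2 removes the tert-butyl group to lactone acid F12, and decarboxylative Mannich methylenation (aq. CH2O, Et2NH; then NaOAc, AcOH, 80 °C) returns to 12.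

3. Step 14 (ethyl addition, with the labile aldehyde of step 13). The α-acyloxy aldehyde may epimerise at C8 by enolisation, and the magnesium alkoxide at C9 may take over the acyl group from O8 (1,2-acyl migration), which after step 15 would give the regioisomeric C8 ketone. Fallback by acyl cross-coupling, setting out from 19 and coming back at 22 without any aldehyde or alkoxide: 19 is oxidised to carboxylic acid F13 (TEMPO, PhI(OAc)2, MeCN/H2O), converted into S-ethyl thioester F14 (EtSH, DCC, DMAP, CH2Cl2), and coupled with EtZnI (Fukuyama coupling; PdCl2(PPh3)2, toluene, rt) to give 22 directly.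

Further compounds
F1 | step 18 | (E)-3,7-dimethyl-1-(prop-2-en-1-yloxy)octa-2,6-diene (allyl geranyl ether) | C=CCOC/C=C(\C)CCC=C(C)C
F2 | step 18 | 2,2-dimethyl-3-[(E)-3-methyl-5-(prop-2-en-1-yloxy)pent-3-en-1-yl]oxirane (racemic) | C=CCOC/C=C(\C)CCC1OC1(C)C
F3 | step 18 | (E)-4-methyl-6-(prop-2-en-1-yloxy)hex-4-enal | C=CCOC/C=C(\C)CCC=O
F4 | step 18 | dicyclohexylboron aldolate of F5 | C=C1C(=O)O[C@@H](C=C)[C@H]1[C@@H](OC(=O)[C@]2(C)O[C@@H]2C)C(=O)[C@@H](C)[C@@H](OB(C2CCCCC2)C2CCCCC2)CC/C(C)=C/COCC=C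
F5 | step 18 | (1R,3S,4S,7E)-1-[(2S,3S)-2-ethenyl-4-methylidene-5-oxooxolan-3-yl]-4-hydroxy-3,7-dimethyl-2-oxo-9-(prop-2-en-1-yloxy)non-7-en-1-yl (2R,3R)-2,3-dimethyloxirane-2-carboxylate | C=C1C(=O)O[C@@H](C=C)[C@H]1[C@@H](OC(=O)[C@]2(C)O[C@@H]2C)C(=O)[C@@H](C)[C@@H](O)CC/C(C)=C/COCC=C
F6 | step 7 | tert-butyl (1S)-1-[(4R,5S)-5-[(tert-butyldiphenylsilyl)oxymethyl]-2,2-dimethyl-1,3-dioxolan-4-yl]prop-2-en-1-yl propanedioate | C=C[C@H](OC(=O)CC(=O)OC(C)(C)C)[C@H]1OC(C)(C)O[C@H]1CO[Si](c1ccccc1)(c1ccccc1)C(C)(C)C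
F7 | step 7 | tert-butyl (2S,3S,4S)-1-[(tert-butyldiphenylsilyl)oxy]-2,3-dihydroxyhex-5-en-4-yl propanedioate | C=C[C@H](OC(=O)CC(=O)OC(C)(C)C)[C@@H](O)[C@@H](O)CO[Si](c1ccccc1)(c1ccccc1)C(C)(C)C
F8 | step 7 | cyclic sulfite of F7 (sulfur epimers) | C=C[C@H](OC(=O)CC(=O)OC(C)(C)C)[C@H]1OS(=O)O[C@H]1CO[Si](c1ccccc1)(c1ccccc1)C(C)(C)C
F9 | step 7 | cyclic sulfate of F7 | C=C[C@H](OC(=O)CC(=O)OC(C)(C)C)[C@H]1OS(=O)(=O)O[C@H]1CO[Si](c1ccccc1)(c1ccccc1)C(C)(C)C
F10 | step 7 | sodium (1R)-1-[(2S,3S)-4-(tert-butoxycarbonyl)-2-ethenyl-5-oxooxolan-3-yl]-2-[(tert-butyldiphenylsilyl)oxy]ethyl sulfate (C11 epimers) | CC(C)(C)OC(=O)C1C(=O)O[C@@H](C=C)[C@H]1[C@@H](OS(=O)(=O)[O-])CO[Si](c1ccccc1)(c1ccccc1)C(C)(C)C.[Na+]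
F11 | step 7 | tert-butyl (4R,5S)-4-[(1R)-2-[(tert-butyldiphenylsilyl)oxy]-1-hydroxyethyl]-5-ethenyl-2-oxooxolane-3-carboxylate (C11 epimers) | CC(C)(C)OC(=O)C1C(=O)O[C@@H](C=C)[C@H]1[C@@H](O)CO[Si](c1ccccc1)(c1ccccc1)C(C)(C)C
F12 | step 7 | (4R,5S)-4-[(1R)-2-[(tert-butyldiphenylsilyl)oxy]-1-hydroxyethyl]-5-ethenyl-2-oxooxolane-3-carboxylic acid (C11 epimers) | OC(=O)C1C(=O)O[C@@H](C=C)[C@H]1[C@@H](O)CO[Si](c1ccccc1)(c1ccccc1)C(C)(C)C
F13 | step 14 | (2R)-2-[(2R,3R)-2,3-dimethyloxirane-2-carbonyl]oxy-2-[(2S,3S)-2-ethenyl-4-methylidene-5-oxooxolan-3-yl]acetic acid | C=C1C(=O)O[C@@H](C=C)[C@H]1[C@@H](OC(=O)[C@]2(C)O[C@@H]2C)C(=O)O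
F14 | step 14 | S-ethyl thioester of F13 | C=C1C(=O)O[C@@H](C=C)[C@H]1[C@@H](OC(=O)[C@]2(C)O[C@@H]2C)C(=O)SCC
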